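**Plan**

- Retrosynthesis cuts, in this order: the aryl–CH2 bond of the allyl group (back to an aryl triflate); the C–aryl and C–H bonds at the CH(Ar) carbon (back to a benzo-fused 1,4-dioxin-2-one and an aryl Grignard reagent); the bond between the benzene ring and the oxygen on that carbon (back, by a 1,2-shift, to a spiro carbon); the O–CH(CH3) bond (back to hydroquinone and (R)-2-chloropropanoic acid).
- Forward order: aryl ether first, then oxidative dearomatisation to a five-membered spiro lactone (1,3-dioxolan-4-one), which is enlarged to the aromatic six-membered 1,4-dioxin-2-one; the trimethoxyphenyl ring and the allyl chain are attached afterwards.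
- Enabling feature: the benzene ring of the benzodioxane carries its two ring oxygens on adjacent carbons and the allyl group para to the oxygen bound to CH(CH3). A p-quinone monoketal gives exactly this pattern when the acyl oxygen moves from the spiro carbon to the neighbouring ring carbon. The dienone C=O para to the spiro carbon becomes the phenol that marks the allyl position, so the two dioxane oxygens are told apart without a differentiated catechol.
- Stereochemistry: the CH(CH3) centre (S) comes from (R)-2-chloropropanoic acid by SN2 inversion; the CH(Ar) centre (R, cis) comes from hydride delivery to a cyclic oxocarbenium ion anti to the neighbouring methyl group.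

Key step: step 3

Assumption: (3,4,5-trimethoxyphenyl)magnesium bromide 8 is bought as its THF solution (it can equally be made from 5-bromo-1,2,3-trimethoxybenzene and Mg).

**Step 1**
Reactants: 1 hydroquinone; 2 (R)-2-chloropropanoic acid
Product: 3 (S)-2-(4-hydroxyphenoxy)propanoic acid
Conditions: 1 (3 equiv), NaOH (aq), Na2S2O4 (cat.), N2, reflux; then HCl
Reagents that add atoms: none
Why: Williamson ether synthesis: the phenoxide should displace chloride from the α-carbon of the carboxylate by SN2 with inversion, which sets the (S) configuration at the O–CH(CH3) carbon, and the excess of 1 limits double alkylation.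

**Step 2**
Reactants: 3 (S)-2-(4-hydroxyphenoxy)propanoic acid
Product: 4 (3S)-3-methyl-1,4-dioxaspiro[4.5]deca-6,9-diene-2,8-dione
Conditions: PhI(OAc)2 (1.05 equiv), MeCN, 0 °C
Reagents that add atoms: none
Why: Hypervalent-iodine oxidative dearomatisation of a p-alkoxyphenol: the tethered carboxylate should trap the phenoxonium ion at the alkoxy-bearing para carbon (5-exo spirolactonisation) to give the quinone-monoketal-type spiro acylal, whose spiro carbon is not stereogenic because the dienone ring is symmetric, while the existing stereocentre is not involved.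

**Step 3**
Reactants: 4 (3S)-3-methyl-1,4-dioxaspiro[4.5]deca-6,9-diene-2,8-dione
Product: 6 (3S)-7-hydroxy-3-methyl-1,4-benzodioxin-2(3H)-one, via ring-opened quinone oxocarbenium carboxylate 5 (not isolated)
Conditions: TfOH (5 mol%), (CF3)2CHOH/CH2Cl2 1:4, 0.01 M, −20 to 0 °C
Reagents that add atoms: none
Why: Proposed new method: the acid should ionise the spiro acylal at its C–O(acyl) bond, because the carboxylate is by far the better leaving group and the remaining ether oxygen stabilises the quinone oxocarbenium ion, and the tethered carboxyl group, which can reach only the ring carbon next to the former spiro carbon, should add there to give an alkoxy-stabilised arenium ion that loses a proton and becomes aromatic (net 1,2-acyloxy shift). The closest known reaction type is the acid-mediated dienone–phenol rearrangement of spirodienone lactones and of p-quinol esters, together with the acid-induced substitution chemistry of quinone monoketals. The six-membered 1,4-dioxin-2-one ring closes in a 6-exo-trig mode onto a ring carbon adjacent to the spiro centre, so the five-membered spiro ring is enlarged by one ring carbon. No new stereocentre is formed, and the CH(CH3) centre is not touched under these non-basic conditions. The step needs regioselectivity for the acyl oxygen to move and for the new C–O bond to form next to the retained ether oxygen: the first is secured by the leaving-group difference between carboxylate and alkoxide, the second by the symmetry of the dienone ring (its two carbons next to the spiro centre are equivalent), and the dilute, non-nucleophilic medium is meant to keep external nucleophiles and the product phenol from intercepting the cation.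

**Step 4**
Reactants: 6 (3S)-7-hydroxy-3-methyl-1,4-benzodioxin-2(3H)-one
Product: 7 (3S)-3-methyl-2-oxo-2,3-dihydro-1,4-benzodioxin-7-yl trifluoromethanesulfonate
Conditions: Tf2O (1.1 equiv), pyridine (2 equiv), CH2Cl2, −20 to 0 °C
Reagents that add atoms: trifluoromethanesulfonic anhydride, O=S(=O)(OS(=O)(=O)C(F)(F)F)C(F)(F)F
Why: O-Sulfonylation of the phenol gives the aryl triflate that later carries the allyl group; the weak base and low temperature should leave the enolisable aryl lactone and its α-stereocentre intact.

**Step 5**
Reactants: 7 (3S)-3-methyl-2-oxo-2,3-dihydro-1,4-benzodioxin-7-yl trifluoromethanesulfonate; 8 (3,4,5-trimethoxyphenyl)magnesium bromide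
Product: 9 (2S)-3-hydroxy-2-methyl-3-(3,4,5-trimethoxyphenyl)-2,3-dihydro-1,4-benzodioxin-6-yl trifluoromethanesulfonate (cyclic hemiketal; both configurations at the hemiketal carbon)
Conditions: 8 (1.05 equiv, slow addition), THF, −78 °C; then H2O at −78 °C
Reagents that add atoms: none
Why: Grignard addition to the activated aryl lactone should stop at the magnesium hemiketalate, which is held by chelation to the ring ether oxygen at −78 °C, so that one aryl group is delivered and the cyclic hemiketal results on protonation; the aryl triflate is inert to the Grignard reagent at this temperature, and the new hemiketal centre is removed in step 6.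

**Step 6**
Reactants: 9 (2S)-3-hydroxy-2-methyl-3-(3,4,5-trimethoxyphenyl)-2,3-dihydro-1,4-benzodioxin-6-yl trifluoromethanesulfonate
Product: 11 (2S,3R)-2-methyl-3-(3,4,5-trimethoxyphenyl)-2,3-dihydro-1,4-benzodioxin-6-yl trifluoromethanesulfonate (cis), via benzodioxinylium ion 10 (not isolated)
Conditions: Et3SiH (4 equiv), CF3CO2H (10 equiv), CH2Cl2, −40 to −10 °C
Reagents that add atoms: none
Why: Ionic hydrogenation (reductive deoxygenation of a hemiketal with silane and acid): in the aryl-stabilised cyclic oxocarbenium ion 10 the neighbouring methyl group should stand pseudo-axial to avoid allylic strain with the aryl group, so hydride should add on the face anti to it, leaving H trans and the aryl group cis to CH3, which sets the (3R) centre.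

**Step 7**
Reactants: 11 (2S,3R)-2-methyl-3-(3,4,5-trimethoxyphenyl)-2,3-dihydro-1,4-benzodioxin-6-yl trifluoromethanesulfonate; 12 allyltributylstannane
Product: 13 (2S,3R)-2-methyl-6-(prop-2-en-1-yl)-3-(3,4,5-trimethoxyphenyl)-2,3-dihydro-1,4-benzodioxine (CNP0000093.1)
Conditions: Pd(PPh3)4 (5 mol%), LiCl (3 equiv), DMF, 90 °C
Reagents that add atoms: none
Why: Stille coupling of an aryl triflate with an allylstannane (LiCl-assisted transmetalation) should install the allyl group at the carbon that the key step marked with the phenol, without touching the two stereocentres.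

**Compound list**

1 | hydroquinone | Oc1ccc(O)cc1 | starting material
2 | (R)-2-chloropropanoic acid | OC(=O)[C@@H](C)Cl | starting material
3 | (S)-2-(4-hydroxyphenoxy)propanoic acid | OC(=O)[C@H](C)Oc1ccc(O)cc1 | intermediate
4 | (3S)-3-methyl-1,4-dioxaspiro[4.5]deca-6,9-diene-2,8-dione (spiro lactone; ether O and acyl O both on the spiro carbon) | O=C1C=CC2(C=C1)OC(=O)[C@H](C)O2 | intermediate
5 | ring-opened quinone oxocarbenium carboxylate (O-alkylated p-benzoquinone cation with the (S)-1-carboxylatoethyl group on oxygen) | [O-]C(=O)[C@H](C)[O+]=C1C=CC(=O)C=C1 | intermediate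
6 | (3S)-7-hydroxy-3-methyl-1,4-benzodioxin-2(3H)-one (OH para to the ring oxygen bound to CH(CH3)) | Oc1ccc2c(c1)OC(=O)[C@H](C)O2 | intermediate
7 | (3S)-3-methyl-2-oxo-2,3-dihydro-1,4-benzodioxin-7-yl trifluoromethanesulfonate | FC(F)(F)S(=O)(=O)Oc1ccc2c(c1)OC(=O)[C@H](C)O2 | intermediate
8 | (3,4,5-trimethoxyphenyl)magnesium bromide | COc1cc([Mg]Br)cc(OC)c1OC | starting material
9 | (2S)-3-hydroxy-2-methyl-3-(3,4,5-trimethoxyphenyl)-2,3-dihydro-1,4-benzodioxin-6-yl trifluoromethanesulfonate (hemiketal carbon unspecified) | FC(F)(F)S(=O)(=O)Oc1ccc2c(c1)OC(O)(c1cc(OC)c(OC)c(OC)c1)[C@H](C)O2 | intermediate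
10 | (2S)-2-methyl-3-(3,4,5-trimethoxyphenyl)-6-(trifluoromethylsulfonyloxy)-2H-1,4-benzodioxin-4-ium trifluoroacetate (cyclic oxocarbenium ion) | FC(F)(F)S(=O)(=O)Oc1ccc2c(c1)[O+]=C(c1cc(OC)c(OC)c(OC)c1)[C@H](C)O2.[O-]C(=O)C(F)(F)F | intermediate
11 | (2S,3R)-2-methyl-3-(3,4,5-trimethoxyphenyl)-2,3-dihydro-1,4-benzodioxin-6-yl trifluoromethanesulfonate (cis) | FC(F)(F)S(=O)(=O)Oc1ccc2c(c1)O[C@H](c1cc(OC)c(OC)c(OC)c1)[C@H](C)O2 | intermediate
12 | allyltributylstannane | C=CC[Sn](CCCC)(CCCC)CCCC | starting material
13 | (2S,3R)-2-methyl-6-(prop-2-en-1-yl)-3-(3,4,5-trimethoxyphenyl)-2,3-dihydro-1,4-benzodioxine (cis; CNP0000093.1) | C=CCc1ccc2c(c1)O[C@H](c1cc(OC)c(OC)c(OC)c1)[C@H](C)O2 | target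

**Summary**

Total step count: 7. Longest linear sequence: 7 steps (1 → 3 → 4 → 6 → 7 → 9 → 11 → 13).

Steps most likely to fail:

1. Step 3 (Proposed new method). The quinone oxocarbenium ion may partition the wrong way: capture by an external nucleophile at the carbon next to the C=O group, arylation by the product phenol, or shift of the ether oxygen in place of the acyl oxygen, which would put the phenol para to the wrong ring oxygen. Fallback with known chemistry and no dearomatisation: from 2, O-alkylation of 5-bromo-2-hydroxybenzaldehyde F1 (aq NaOH, reflux; then HCl) should give (S)-2-(4-bromo-2-formylphenoxy)propanoic acid F2. Dakin-type Baeyer–Villiger oxidation (mCPBA, CH2Cl2; then aq NaOH; then HCl) should give (S)-2-(4-bromo-2-hydroxyphenoxy)propanoic acid F3, and acid-catalysed lactonisation (TsOH, toluene, reflux, water separator) should give (3S)-7-bromo-3-methyl-1,4-benzodioxin-2(3H)-one F4, in which bromide takes the role of the triflate. Addition of 8 as in step 5 should give (2S)-6-bromo-3-hydroxy-2-methyl-3-(3,4,5-trimethoxyphenyl)-2,3-dihydro-1,4-benzodioxine F5, reduction as in step 6 should give (2S,3R)-6-bromo-2-methyl-3-(3,4,5-trimethoxyphenyl)-2,3-dihydro-1,4-benzodioxine F6, and Stille coupling of F6 with 12 comes back to the route at 13.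

2. Step 5. A second aryl group may be transferred after collapse of the tetrahedral intermediate to the ring-opened ketone, and the basic reagent may enolise the lactone and erode the α-stereocentre. Fallback: from 7, ring-opening with N,O-dimethylhydroxylamine hydrochloride and AlMe3 (CH2Cl2, 0 °C) should give (S)-2-[2-hydroxy-4-(trifluoromethylsulfonyloxy)phenoxy]-N-methoxy-N-methylpropanamide F7. Treatment with 8 (2.2 equiv, THF, −40 °C) then delivers a single aryl group through the stable chelated adduct, and the keto-phenol set free on work-up closes to the hemiketal, which comes back to the route at 9.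

3. Step 6. Hydride delivery may show poor facial selectivity, the oxocarbenium ion may lose the proton at CH(CH3) reversibly (loss of configuration through the enol ether), and the acid may ionise the benzylic C–O bond of the product (cis-to-trans equilibration). Fallback: from 9, reduction of its ring-opened keto-phenol form under non-chelation control (L-Selectride, THF, −78 °C) should give the threo alcohol 3-hydroxy-4-[(1S,2S)-1-hydroxy-1-(3,4,5-trimethoxyphenyl)propan-2-yl]oxyphenyl trifluoromethanesulfonate F8. Mitsunobu etherification (PPh3, DIAD, THF, 0 °C; SN2 inversion at the benzylic carbon) then closes the dioxane ring and comes back to the route at 11.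

**Further compounds**

F1 | step 3 | 5-bromo-2-hydroxybenzaldehyde | O=Cc1cc(Br)ccc1O
F2 | step 3 | (S)-2-(4-bromo-2-formylphenoxy)propanoic acid | OC(=O)[C@H](C)Oc1ccc(Br)cc1C=O
F3 | step 3 | (S)-2-(4-bromo-2-hydroxyphenoxy)propanoic acid | OC(=O)[C@H](C)Oc1ccc(Br)cc1O
F4 | step 3 | (3S)-7-bromo-3-methyl-1,4-benzodioxin-2(3H)-one | Brc1ccc2c(c1)OC(=O)[C@H](C)O2
F5 | step 3 | (2S)-6-bromo-3-hydroxy-2-methyl-3-(3,4,5-trimethoxyphenyl)-2,3-dihydro-1,4-benzodioxine | Brc1ccc2c(c1)OC(O)(c1cc(OC)c(OC)c(OC)c1)[C@H](C)O2
F6 | step 3 | (2S,3R)-6-bromo-2-methyl-3-(3,4,5-trimethoxyphenyl)-2,3-dihydro-1,4-benzodioxine | Brc1ccc2c(c1)O[C@H](c1cc(OC)c(OC)c(OC)c1)[C@H](C)O2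
F7 | step 5 | (S)-2-[2-hydroxy-4-(trifluoromethylsulfonyloxy)phenoxy]-N-methoxy-N-methylpropanamide | CON(C)C(=O)[C@H](C)Oc1ccc(OS(=O)(=O)C(F)(F)F)cc1O
F8 | step 6 | 3-hydroxy-4-[(1S,2S)-1-hydroxy-1-(3,4,5-trimethoxyphenyl)propan-2-yl]oxyphenyl trifluoromethanesulfonate | C[C@H](Oc1ccc(OS(=O)(=O)C(F)(F)F)cc1O)[C@@H](O)c1cc(OC)c(OC)c(OC)c1
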